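**Conventions.** Prenyl = 3-methylbut-2-en-1-yl; isobutyryl = 2-methylpropanoyl; TES = triethylsilyl. Skeleton numbering used throughout: C1 (isobutyryl bridgehead), C2 (CMe2), C3 (CH-prenyl), C4 (CH2), C5 (prenyl bridgehead), C6 (carbinol), C7 (ring ketone), C8 (bridging ketone), C9 (isobutyryl carbonyl), C10–C13 (side chain on C6, C10 the carbonyl, C13 the carbinol carbon).

## The problem

The target is a bicyclo[3.2.1]octane in which a five-membered ring (C1, C7, C6, C5, C8) and a six-membered ring (C1–C5, C8) share the bridgeheads C1 and C5 and the bridging ketone C8. C1, C2, C5 and C6 are fully substituted, and the C1–C2 bond joins two quaternary carbons. There are four stereocentres. C1 and C5 are tied to each other by the bridge, so only C5 has to be set in the absolute sense. C3 carries its prenyl group equatorial on the chair six-membered ring, the favoured position, so it can be set by equilibration at a stage where C3 is epimerisable. C6 carries the hydroxyl group endo and the acyl chain exo (syn to C8), which is the outcome of exo-face attack on a C6 ketone. The fragile elements are: the non-enolisable array of ketones around C1 (retro-Claisen cleavage by hydroxide, alkoxide or amide); the tertiary ketol at C6, which is an aldol of the C8 ketone (retro-aldol as its alkoxide); the (Z)-γ-hydroxy enone (Z to E isomerisation, ring–chain tautomerism); and two prenyl alkenes (acid, electrophilic oxidants). The enabling feature is that, with C6 and C7 both at the ketone level, C1 and C5 are the two carbon acids of a 3-acylcyclopentane-1,2,4-trione. They are spanned by C4–C3–C2, whose termini are a primary carbon (C4) and a gem-dimethyl carbon (C2). This is the pattern left by an allylic electrophile and a β,β-dimethyl Michael acceptor held in one enal, whose formyl group on C3 is a latent prenyl group.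

## Retrosynthesis

**Side chain (25 to 21).** The (Z)-4-hydroxy-4-methylpent-2-enoyl group of target 25 is cut at the C13–methyl bond and at the two carbonyl oxygens. This leads through silyl ether 24 and the (Z)-enedione 23 to the 5-methylfuran-2-yl group of 21. Aldol or olefination routes to this enone would give the E isomer; a furan delivers the Z geometry from its ring. The forward steps must oxidise the furan in the presence of two prenyl groups and add one methyl group to the only unhindered ketone. The C6 oxygen stays silylated throughout, so that the opened furan cannot close on it as a hemiketal.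

**C3 prenyl group (21 to 18).** The prenyl alkene of 21 is cut by a Wittig disconnection to aldehyde 20, and one carbon is removed through enol ether 19 to the C3 carbaldehyde 18. This keeps the C3 substituent at the oxidation level the annulation delivers. The homologation is placed after C6 has been functionalised, because only then is every ketone (C7, C8, C9) flanked by two fully substituted carbons and inert to ylides.

**C6–C10 bond (18 to 12).** Aldehyde 18 is taken back to its dimethyl acetal 17. Cutting the C6–furyl bond of 17 gives 2-methylfuran 14 and the vicinal diketone 13, which is the acetal of the annulation product 12. C6 is the more accessible carbonyl of the diketone and its exo face is open, so one addition should set the last stereocentre. A discrete acetal is preferred to masking the aldehyde in the flask with an amide base, since nitrogen nucleophiles would attack the strained diketone and cleave it.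

**Key disconnection (12 to 5 and 10).** Cutting C4–C5 and C1–C2 removes the whole three-carbon bridge of 12. This returns the monocyclic trione 5, which has no fixed stereocentre, and the eight-carbon enal 10. Compared with the cuts at C1–C7 or C6–C7 it removes both quaternary-centre problems and all three stereocentres in one operation, and it is convergent. The forward reaction asks for alkylation of the dianion of 5 at C5 by the acetoxymethyl carbon under a chiral ammonium salt, giving the ring-open enal 11, and then Michael closure of C1 onto the β,β-dimethyl carbon. The triketone enolate of 11 is far more stable than the aldehyde enolate of the adduct, so the closure is planned after the base has been buffered with a weak acid, in the same flask.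

**Trione 5.** The five-membered ring is cut at the two bonds to the vicinal carbonyl carbons, giving diethyl oxalate 4 and β-diketone 3. Diketone 3 is cut at the C–acyl bond into 6-methylhept-5-en-2-one 1 and methyl isobutyrate 2. The prenyl group of 5 is already present in 1.

**Enal 10.** The aldehyde is taken back to alcohol 9, the monoacetate of the symmetrical diol 7, which comes from reduction of diethyl isopropylidenemalonate 6. Mono-acylation through the cyclic orthoester 8 avoids a statistical mixture.

## Roads not taken

**Alternative 1:** De Mayo photocycloaddition. The cut is at C6–C7 and at the C1–C9 bond to the isobutyryl group. In the forward direction a preformed cyclohexanone carries a silyloxymethylene group on C1 (C1=C7) and an enolised β-keto ester arm on C5 (C6=C9). Irradiation gives a crossed [2+2] adduct, and retro-aldol cleavage of C6–C9 leaves the bicycle A1 with the isobutyryl group on C1.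
- Merits: the most congested bond, from the bridgehead to the acyl carbon, forms within the molecule and irreversibly, with no equilibrium against a stabilised triketone enolate. The six-membered ring with C3 and C5 is built beforehand by ordinary cyclohexanone chemistry.
- Weak points: both prenyl groups must travel as acetals, because the alkenes would intercept the excited enone, and must be rebuilt by two late olefinations. In A1, C7 is a silyloxy carbinol and C6 a CH–ester, so oxidation at C7, hydroxylation at C6 and conversion of the ester into the hydroxy-enoyl ketone all remain. The crossed mode of addition and the absolute configuration at C5 must be secured in a long linear substrate synthesis.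
- Comparison: this road is better exactly where the chosen plan is weakest, the C1 quaternary centre. Against that the chosen plan sets convergence, short fragment syntheses (two and three steps), and arrival at the correct oxidation level at C6, C7 and C8.

**Alternative 2:** Claisen closure at the acylated bridgehead. The cut is C1–C7. The β-diketone enolate at C1 of a 2-isobutyrylcyclohexanone attacks the ester carbon of an axial α-silyloxy ester arm on C5, giving A2, held as its C6 enolate until work-up.
- Merits: a classical acylation; both prenyl groups and the C3 and C5 centres are in place before the closure. C6 emerges oxygenated and nucleophilic, so the side chain could be introduced as an acyl electrophile from the exo face. That end game could be shorter than the furan addition, oxidation and methylation used here.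
- Weak points: the Claisen product is a non-enolisable triacyl carbon, so the closure is reversible and is held only by enolisation at C6 inside a strained five-membered ring. The ester arm must be axial. The cyclohexanone with quaternary C5, gem-dimethyl C2 and the C3 prenyl group needs a long, linear, stereocontrolled synthesis.
- Comparison: equal or better after the ring is closed, clearly worse before it. The chosen plan reaches its bicycle in six steps overall.

**Alternative 3:** Desymmetrising seleno-carbocyclisation. The cut is C1–C2 alone. A selenium electrophile under a chiral Lewis-base catalyst activates one of the two enantiotopic prenyl groups of achiral cohulupone A3, and the enol carbon C1 opens the seleniranium ion at C2 to give A4.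
- Merits: A3 is one prenylation away from trione 5, so the bicycle would appear at step 3. One catalytic step would set C1, C3 and C5. The ring closure is irreversible, unlike a Michael addition of a triketone.
- Weak points: enol oxygen, not carbon, is the usual nucleophile toward seleniranium ions in such triones, leading to cyclic ethers. Enantioselective variants with trisubstituted alkenes and carbon nucleophiles are scarce, and seleniranium ions can racemise by transfer between alkenes. The C3–Se bond of A4 must then be turned into a C3–prenyl bond by radical chemistry, which tends to deliver the reversed prenyl isomer or needs an allylation and metathesis detour.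
- Comparison: if the C-selective closure worked this would be the shortest route, and on step count it beats the chosen plan. The chosen plan sets against it a closely related annulation known in the acylphloroglucinol series with the same enal and catalyst class, and a carbon substituent placed directly on C3 under thermodynamic control.

Key step: step 6

**Assumptions.**
- The cinchonidine-derived ammonium salt is taken to give the (5R) configuration of 11; if the sense of induction is the opposite, the pseudoenantiomeric cinchonine-derived salt is used with no other change.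
- The target is treated as the open-chain (Z)-γ-hydroxy enone as drawn; its five-membered lactol is a ring–chain tautomer and not a separate compound.

## Route

Step 1
Reactants: 1 6-methylhept-5-en-2-one; 2 methyl isobutyrate
Product: 3 2,9-dimethyldec-8-ene-3,5-dione
Conditions: NaH (2.2 equiv), THF, reflux; then 1 M HCl, 0 °C
Reagents that add atoms: none
Why: Crossed Claisen condensation; the methyl ketone is acylated at its methyl group and the product is drained as its β-diketonate, while methyl isobutyrate cannot self-condense productively because its Claisen product has no acidic hydrogen between the carbonyls.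

Step 2
Reactants: 3 2,9-dimethyldec-8-ene-3,5-dione; 4 diethyl oxalate
Product: 5 3-isobutyryl-5-prenylcyclopentane-1,2,4-trione (enol form; C5 labile)
Conditions: NaOEt (3 equiv), EtOH–toluene, reflux; then 2 M HCl, 0 °C
Reagents that add atoms: none
Why: Double Claisen condensation with an oxalate ester (acylation then Dieckmann-type closure), the standard entry to 3,5-disubstituted cyclopentane-1,2,4-triones. Closure through the CH2 and not the isopropyl CH should prevail under these reversible conditions, because only that product keeps an acidic ring hydrogen and is removed as a dianion.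

Step 3
Reactants: 6 diethyl isopropylidenemalonate
Product: 7 2-(propan-2-ylidene)propane-1,3-diol
Conditions: i-Bu2AlH (4.5 equiv), CH2Cl2, −78 → 0 °C; aq. potassium sodium tartrate
Reagents that add atoms: none
Why: 1,2-Reduction of both conjugated esters; dialkylaluminium hydrides reduce alkylidene malonates to the allylic diols without conjugate reduction.

Step 4
Reactants: 7 2-(propan-2-ylidene)propane-1,3-diol
Product: 9 2-(hydroxymethyl)-3-methylbut-2-en-1-yl acetate, via cyclic orthoester 8 (not isolated)
Conditions: MeC(OMe)3 (1.2 equiv), pyridinium p-toluenesulfonate (2 mol %), CH2Cl2, 23 °C; then H2O, 23 °C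
Reagents that add atoms: trimethyl orthoacetate, CC(OC)(OC)OC; water, O
Why: Mono-acetylation of a symmetrical 1,3-diol through its cyclic orthoester, whose hydrolysis can only give the mono-ester, so no statistical mixture arises.

Step 5
Reactants: 9 2-(hydroxymethyl)-3-methylbut-2-en-1-yl acetate
Product: 10 2-(acetoxymethyl)-3-methylbut-2-enal
Conditions: Dess–Martin periodinane (1.2 equiv), CH2Cl2, 0 → 23 °C
Reagents that add atoms: none
Why: Dess–Martin oxidation of a primary allylic alcohol; the acetate and the tetrasubstituted alkene are inert, and the alkene has no geometry to lose.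

Step 6
Reactants: 5 3-isobutyryl-5-prenylcyclopentane-1,2,4-trione; 10 2-(acetoxymethyl)-3-methylbut-2-enal
Product: 12 (1R,3R,5R)-1-isobutyryl-2,2-dimethyl-6,7,8-trioxo-5-prenylbicyclo[3.2.1]octane-3-carbaldehyde, via ring-open enal 11 (not isolated)
Conditions: O-allyl-N-(9-anthracenylmethyl)cinchonidinium bromide (20 mol %), CsOH·H2O (3 equiv), CH2Cl2, −50 °C; then 10 (1.5 equiv), −50 °C; then AcOH (10 equiv), −50 → 23 °C
Reagents that add atoms: none
Why: Proposed new method: the closest known reaction type is the alkylative dearomatisation–annulation of prenylated acylphloroglucinols with this acetoxymethyl enal under achiral and chiral phase-transfer conditions, which gives bicyclo[3.3.1]nonane triones; here the nucleophile is the ring-contracted acylcyclopentanetrione. CsOH forms the dianion of 5, whose less stabilised carbon C5 displaces acetate at the primary allylic carbon of 10 (SN2; the β,β-dimethyl terminus is too hindered for a carbon that becomes quaternary), which forms C4–C5 and leaves 11 as its triketone enolate. The planar C5 is ion-paired with the chiral ammonium cation, which screens one enantiotopic face, so C5 is set by the catalyst. The enolate of 11 is much more stable than the aldehyde enolate that ring closure would produce, so closure is not expected under stoichiometric base; in the acetic acid buffer C1 adds to the enal carbon C2 and the aldehyde enolate is protonated at once, which forms C1–C2 and closes the six-membered ring C1–C2–C3–C4–C5–C8 in a 6-endo-trig mode. C1 can only bond on the face of the five-membered ring that carries the C4 arm, so its configuration follows from C5. C3 stays epimerisable through the enol in the buffer and should settle with the formyl group equatorial, away from the C6–C7 bridge. The step needs alkylation at C5 before C1 and carbon rather than oxygen bonding in both stages: the first is secured by forming the dianion completely before 10 is added, the second by the soft allylic and Michael electrophiles and by the ready reversal of an oxa-Michael adduct.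

Step 7
Reactants: 12 (1R,3R,5R)-1-isobutyryl-2,2-dimethyl-6,7,8-trioxo-5-prenylbicyclo[3.2.1]octane-3-carbaldehyde
Product: 13 (1R,3R,5R)-3-(dimethoxymethyl)-1-isobutyryl-2,2-dimethyl-5-prenylbicyclo[3.2.1]octane-6,7,8-trione
Conditions: MeOSiMe3 (2.5 equiv), Me3SiOTf (5 mol %), CH2Cl2, −78 °C; pyridine quench
Reagents that add atoms: methoxytrimethylsilane, CO[Si](C)(C)C
Why: Aprotic acetalisation with an alkoxysilane and catalytic silyl triflate is selective for aldehydes over ketones flanked by quaternary carbons. It avoids the protic nucleophiles and bases that could cleave the non-enolisable polyketone.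

Step 8
Reactants: 13 (1R,3R,5R)-3-(dimethoxymethyl)-1-isobutyryl-2,2-dimethyl-5-prenylbicyclo[3.2.1]octane-6,7,8-trione; 14 2-methylfuran
Product: 17 (1R,3R,5S,6S)-3-(dimethoxymethyl)-1-isobutyryl-2,2-dimethyl-6-(5-methylfuran-2-yl)-5-prenyl-6-(triethylsilyloxy)bicyclo[3.2.1]octane-7,8-dione, via 5-methyl-2-furyllithium 15 (not isolated), via lithium alkoxide 16 (not isolated)
Conditions: 14, n-BuLi, THF, 0 °C; then 13, THF, −78 °C; then Et3SiOTf (1.5 equiv), −78 → −40 °C
Reagents that add atoms: triethylsilyl trifluoromethanesulfonate, CC[Si](CC)(CC)OS(=O)(=O)C(F)(F)F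
Why: 1,2-Addition of a heteroaryllithium to the vicinal diketone at C6, the carbonyl next to the less encumbered bridgehead. Attack comes from the exo face syn to the one-carbon bridge, because the endo face is screened by the axial hydrogen on C3; this sets C6 with oxygen endo. The alkoxide is silylated in the same flask before retro-aldol cleavage of C5–C6 can set in.

Step 9
Reactants: 17 (1R,3R,5S,6S)-3-(dimethoxymethyl)-1-isobutyryl-2,2-dimethyl-6-(5-methylfuran-2-yl)-5-prenyl-6-(triethylsilyloxy)bicyclo[3.2.1]octane-7,8-dione
Product: 18 (1R,3R,5S,6S)-1-isobutyryl-2,2-dimethyl-6-(5-methylfuran-2-yl)-7,8-dioxo-5-prenyl-6-(triethylsilyloxy)bicyclo[3.2.1]octane-3-carbaldehyde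
Conditions: pyridinium p-toluenesulfonate (0.2 equiv), acetone–H2O (10:1), 50 °C
Reagents that add atoms: water, O
Why: Mild acid hydrolysis of a dimethyl acetal; the hindered tertiary TES ether and the 2,5-disubstituted furan should survive, and the equatorial C3 configuration is the thermodynamic one.

Step 10
Reactants: 18 (1R,3R,5S,6S)-1-isobutyryl-2,2-dimethyl-6-(5-methylfuran-2-yl)-7,8-dioxo-5-prenyl-6-(triethylsilyloxy)bicyclo[3.2.1]octane-3-carbaldehyde
Product: 19 (1R,3S,5S,6S)-1-isobutyryl-3-(2-methoxyethenyl)-2,2-dimethyl-6-(5-methylfuran-2-yl)-5-prenyl-6-(triethylsilyloxy)bicyclo[3.2.1]octane-7,8-dione (E/Z mixture)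
Conditions: MeOCH2PPh3Cl, KN(SiMe3)2, THF, 0 °C; then 18, −78 → 0 °C
Reagents that add atoms: (methoxymethyl)triphenylphosphonium chloride, COC[P+](c1ccccc1)(c1ccccc1)c1ccccc1.[Cl-]
Why: Wittig methoxymethylenation of the only unhindered carbonyl; C7, C8 and C9 are each flanked by two fully substituted carbons. Low temperature keeps enolisation of the α-branched aldehyde to a minimum.

Step 11
Reactants: 19 (1R,3S,5S,6S)-1-isobutyryl-3-(2-methoxyethenyl)-2,2-dimethyl-6-(5-methylfuran-2-yl)-5-prenyl-6-(triethylsilyloxy)bicyclo[3.2.1]octane-7,8-dione
Product: 20 (1R,3S,5S,6S)-1-isobutyryl-2,2-dimethyl-6-(5-methylfuran-2-yl)-3-(2-oxoethyl)-5-prenyl-6-(triethylsilyloxy)bicyclo[3.2.1]octane-7,8-dione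
Conditions: TsOH·H2O (0.2 equiv), acetone–H2O (10:1), 23 °C
Reagents that add atoms: water, O
Why: Acid hydrolysis of a methyl enol ether completes the one-carbon homologation; C3 is no longer α to a carbonyl and is fixed from here on.

Step 12
Reactants: 20 (1R,3S,5S,6S)-1-isobutyryl-2,2-dimethyl-6-(5-methylfuran-2-yl)-3-(2-oxoethyl)-5-prenyl-6-(triethylsilyloxy)bicyclo[3.2.1]octane-7,8-dione
Product: 21 (1R,3R,5S,6S)-1-isobutyryl-2,2-dimethyl-6-(5-methylfuran-2-yl)-3,5-diprenyl-6-(triethylsilyloxy)bicyclo[3.2.1]octane-7,8-dione
Conditions: i-PrPPh3I, n-BuLi, THF, 0 °C; then 20, −78 → 0 °C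
Reagents that add atoms: isopropyltriphenylphosphonium iodide, CC(C)[P+](c1ccccc1)(c1ccccc1)c1ccccc1.[I-]
Why: Wittig olefination of an unbranched aldehyde with the isopropylidene ylide builds the second prenyl group; enolisation here cannot open the ring, since the enolate carbon is no longer β to C1.

Step 13
Reactants: 21 (1R,3R,5S,6S)-1-isobutyryl-2,2-dimethyl-6-(5-methylfuran-2-yl)-3,5-diprenyl-6-(triethylsilyloxy)bicyclo[3.2.1]octane-7,8-dione
Product: 23 (1R,3R,5S,6S)-1-isobutyryl-2,2-dimethyl-6-[(2Z)-4-oxopent-2-enoyl]-3,5-diprenyl-6-(triethylsilyloxy)bicyclo[3.2.1]octane-7,8-dione, via furan endoperoxide 22 (not isolated)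
Conditions: O2, tetraphenylporphyrin (cat.), visible light, CH2Cl2, −78 °C; then Me2S, −78 → 0 °C
Reagents that add atoms: dioxygen, O=O
Why: [4+2] Cycloaddition of singlet oxygen to an electron-rich 2,5-disubstituted furan, a class that reacts far faster than trisubstituted alkenes do in the ene mode. Reduction of the endoperoxide gives the cis-enedione with the Z geometry taken from the ring; the silyl ether on C6 prevents hemiketal formation of the Achmatowicz type.

Step 14
Reactants: 23 (1R,3R,5S,6S)-1-isobutyryl-2,2-dimethyl-6-[(2Z)-4-oxopent-2-enoyl]-3,5-diprenyl-6-(triethylsilyloxy)bicyclo[3.2.1]octane-7,8-dione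
Product: 24 (1R,3R,5S,6S)-6-[(2Z)-4-hydroxy-4-methylpent-2-enoyl]-1-isobutyryl-2,2-dimethyl-3,5-diprenyl-6-(triethylsilyloxy)bicyclo[3.2.1]octane-7,8-dione
Conditions: MeLi, CeCl3, THF, −78 °C; aq. NH4Cl
Reagents that add atoms: methyllithium, [Li]C
Why: 1,2-Addition of a weakly basic organocerium reagent to the methyl ketone C13, the only carbonyl not attached to a fully substituted carbon. No stereocentre is formed, since C13 then carries two methyl groups.

Step 15
Reactants: 24 (1R,3R,5S,6S)-6-[(2Z)-4-hydroxy-4-methylpent-2-enoyl]-1-isobutyryl-2,2-dimethyl-3,5-diprenyl-6-(triethylsilyloxy)bicyclo[3.2.1]octane-7,8-dione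
Product: 25 (1R,3R,5S,6S)-6-hydroxy-6-[(2Z)-4-hydroxy-4-methylpent-2-enoyl]-1-isobutyryl-2,2-dimethyl-3,5-diprenylbicyclo[3.2.1]octane-7,8-dione
Conditions: HF·pyridine, THF–pyridine, 0 → 23 °C
Reagents that add atoms: none
Why: Desilylation with a buffered acidic fluoride source avoids basic fluoride, which could start retro-aldol cleavage at C6. The gem-dimethyl carbinol cannot dehydrate to a furan, so the side chain survives as the hydroxy enone and its lactol tautomer.

## Compound list

1 | 6-methylhept-5-en-2-one | CC(=O)CCC=C(C)C | starting material
2 | methyl isobutyrate | COC(=O)C(C)C | starting material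
3 | 2,9-dimethyldec-8-ene-3,5-dione | CC(C)C(=O)CC(=O)CCC=C(C)C | intermediate
4 | diethyl oxalate | CCOC(=O)C(=O)OCC | starting material
5 | 3-isobutyryl-5-prenylcyclopentane-1,2,4-trione (enol form, C5 labile) | CC(C)C(=O)C1=C(O)C(=O)C(CC=C(C)C)C1=O | intermediate
6 | diethyl isopropylidenemalonate | CCOC(=O)C(=C(C)C)C(=O)OCC | starting material
7 | 2-(propan-2-ylidene)propane-1,3-diol | CC(C)=C(CO)CO | intermediate
8 | 2-methoxy-2-methyl-5-(propan-2-ylidene)-1,3-dioxane (not isolated) | COC1(C)OCC(=C(C)C)CO1 | intermediate
9 | 2-(hydroxymethyl)-3-methylbut-2-en-1-yl acetate | CC(C)=C(CO)COC(C)=O | intermediate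
10 | 2-(acetoxymethyl)-3-methylbut-2-enal | CC(C)=C(C=O)COC(C)=O | intermediate
11 | (5R)-5-(2-formyl-3-methylbut-2-en-1-yl)-3-isobutyryl-5-prenylcyclopentane-1,2,4-trione (enol form, not isolated) | CC(C)C(=O)C1=C(O)C(=O)[C@](CC=C(C)C)(CC(C=O)=C(C)C)C1=O | intermediate
12 | (1R,3R,5R)-1-isobutyryl-2,2-dimethyl-6,7,8-trioxo-5-prenylbicyclo[3.2.1]octane-3-carbaldehyde | O=C[C@@H]1C[C@]2(CC=C(C)C)C(=O)[C@@](C(=O)C(C)C)(C(=O)C2=O)C1(C)C | intermediate
13 | (1R,3R,5R)-3-(dimethoxymethyl)-1-isobutyryl-2,2-dimethyl-5-prenylbicyclo[3.2.1]octane-6,7,8-trione | COC(OC)[C@@H]1C[C@]2(CC=C(C)C)C(=O)[C@@](C(=O)C(C)C)(C(=O)C2=O)C1(C)C | intermediate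
14 | 2-methylfuran | Cc1ccco1 | starting material
15 | 5-methyl-2-furyllithium (not isolated) | [Li]c1ccc(C)o1 | intermediate
16 | lithium alkoxide of the C6 furyl carbinol, configuration as in 17 (not isolated) | COC(OC)[C@@H]1C[C@]2(CC=C(C)C)C(=O)[C@@](C(=O)C(C)C)(C(=O)[C@@]2(O[Li])c3ccc(C)o3)C1(C)C | intermediate
17 | (1R,3R,5S,6S)-3-(dimethoxymethyl)-1-isobutyryl-2,2-dimethyl-6-(5-methylfuran-2-yl)-5-prenyl-6-(triethylsilyloxy)bicyclo[3.2.1]octane-7,8-dione | COC(OC)[C@@H]1C[C@]2(CC=C(C)C)C(=O)[C@@](C(=O)C(C)C)(C(=O)[C@@]2(O[Si](CC)(CC)CC)c3ccc(C)o3)C1(C)C | intermediate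
18 | (1R,3R,5S,6S)-1-isobutyryl-2,2-dimethyl-6-(5-methylfuran-2-yl)-7,8-dioxo-5-prenyl-6-(triethylsilyloxy)bicyclo[3.2.1]octane-3-carbaldehyde | O=C[C@@H]1C[C@]2(CC=C(C)C)C(=O)[C@@](C(=O)C(C)C)(C(=O)[C@@]2(O[Si](CC)(CC)CC)c3ccc(C)o3)C1(C)C | intermediate
19 | (1R,3S,5S,6S)-1-isobutyryl-3-(2-methoxyethenyl)-2,2-dimethyl-6-(5-methylfuran-2-yl)-5-prenyl-6-(triethylsilyloxy)bicyclo[3.2.1]octane-7,8-dione (E/Z mixture) | COC=C[C@@H]1C[C@]2(CC=C(C)C)C(=O)[C@@](C(=O)C(C)C)(C(=O)[C@@]2(O[Si](CC)(CC)CC)c3ccc(C)o3)C1(C)C | intermediate
20 | (1R,3S,5S,6S)-1-isobutyryl-2,2-dimethyl-6-(5-methylfuran-2-yl)-3-(2-oxoethyl)-5-prenyl-6-(triethylsilyloxy)bicyclo[3.2.1]octane-7,8-dione | O=CC[C@@H]1C[C@]2(CC=C(C)C)C(=O)[C@@](C(=O)C(C)C)(C(=O)[C@@]2(O[Si](CC)(CC)CC)c3ccc(C)o3)C1(C)C | intermediate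
21 | (1R,3R,5S,6S)-1-isobutyryl-2,2-dimethyl-6-(5-methylfuran-2-yl)-3,5-diprenyl-6-(triethylsilyloxy)bicyclo[3.2.1]octane-7,8-dione | CC(C)=CC[C@@H]1C[C@]2(CC=C(C)C)C(=O)[C@@](C(=O)C(C)C)(C(=O)[C@@]2(O[Si](CC)(CC)CC)c3ccc(C)o3)C1(C)C | intermediate
22 | endoperoxide of 21 (4-methyl-2,3,7-trioxabicyclo[2.2.1]hept-5-en-1-yl group on C6, both bridgehead epimers, not isolated) | CC(C)=CC[C@@H]1C[C@]2(CC=C(C)C)C(=O)[C@@](C(=O)C(C)C)(C(=O)[C@@]2(O[Si](CC)(CC)CC)C34C=CC(C)(OO3)O4)C1(C)C | intermediate
23 | (1R,3R,5S,6S)-1-isobutyryl-2,2-dimethyl-6-[(2Z)-4-oxopent-2-enoyl]-3,5-diprenyl-6-(triethylsilyloxy)bicyclo[3.2.1]octane-7,8-dione | CC(C)=CC[C@@H]1C[C@]2(CC=C(C)C)C(=O)[C@@](C(=O)C(C)C)(C(=O)[C@@]2(O[Si](CC)(CC)CC)C(=O)/C=C\C(C)=O)C1(C)C | intermediate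
24 | (1R,3R,5S,6S)-6-[(2Z)-4-hydroxy-4-methylpent-2-enoyl]-1-isobutyryl-2,2-dimethyl-3,5-diprenyl-6-(triethylsilyloxy)bicyclo[3.2.1]octane-7,8-dione | CC(C)=CC[C@@H]1C[C@]2(CC=C(C)C)C(=O)[C@@](C(=O)C(C)C)(C(=O)[C@@]2(O[Si](CC)(CC)CC)C(=O)/C=C\C(C)(C)O)C1(C)C | intermediate
25 | (1R,3R,5S,6S)-6-hydroxy-6-[(2Z)-4-hydroxy-4-methylpent-2-enoyl]-1-isobutyryl-2,2-dimethyl-3,5-diprenylbicyclo[3.2.1]octane-7,8-dione | CC(C)=CC[C@@H]1C[C@]2(CC=C(C)C)C(=O)[C@@](C(=O)C(C)C)(C(=O)[C@@]2(O)C(=O)/C=C\C(C)(C)O)C1(C)C | target

## Step count and least certain steps

Total: 15 steps. Longest linear sequence: 13 steps (6 to 25 through steps 3–15); the trione branch (steps 1 and 2) joins at step 6.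

**Step 6 (key step, proposed new method).** The most likely failure is in the ring closure, not the alkylation. The C-bonded product is strained, joins two quaternary carbons and gives up the enol stabilisation of the triketone. The closure may therefore stall at 11 or divert to the oxygen-bonded dihydropyran formed through the C8 enol oxygen. Incomplete facial discrimination at C5 by an ion pair that has not been tested with this dianion is the second concern.

The fallback uses known chemistry, a cationic instead of a Michael closure; it sets out from trione 5 and returns to the route at 21. The dianion of 5 (NaH, 2.2 equiv, THF–DMPU) is alkylated at C5 with (2S)-1-bromo-5-methyl-2-(prop-1-en-2-yl)hex-4-ene F1, the bromide of (S)-lavandulol obtained by Appel bromination. This reagent brings C4, C3 with its prenyl group and configuration, and C2 as an isopropenyl group, and gives the 5-lavandulyl-5-prenyl trione F2 as both C5 epimers. Formic acid should then protonate the isopropenyl group, and the enol carbon C1 should close on the tertiary cation at C2. This is the cation–enol cyclisation by which acyl-bearing bridgeheads next to CMe2 are made from prenylated acylphloroglucinols. Only the C5 epimer that can hold the C3 prenyl group equatorial is expected to close readily, giving the diprenyl trione F3 after chromatography. F3 has no aldehyde and goes directly into the furyl addition and silylation of step 8 to give 21. The price is loss of catalyst control at C5, a slow substitution by a β-branched primary bromide, and competition from O-cyclisation and from protonation of the prenyl groups.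

**Step 8.** The furyllithium may attack C7 instead of C6, or the lithium alkoxide 16 may fragment by retro-aldol cleavage of C5–C6 before it is silylated; the second is the more likely, since it relieves ring strain. The fallback sets out from 13 and 14 and returns at 17. 2-Methylfuran is used as a π-nucleophile in a Friedel–Crafts hydroxyalkylation of the chelating, s-cis-locked diketone (Cu(OTf)2, 10 mol %, CH2Cl2, 0 °C). No alkali alkoxide is ever formed, and the bulkier nucleophile should favour C6 and the exo face even more. The free tertiary alcohol F4 is then silylated (Et3SiOTf, 2,6-lutidine, CH2Cl2, −78 °C) to give 17.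

**Step 14.** Most likely problems are Z to E isomerisation of the enedione through reversible addition of the new alkoxide, conjugate addition, and attack at C10. The fallback sets out from 23 and returns at 24; it delivers the methyl group to an oxocarbenium ion of the ring-locked, masked enedione instead of to a free ketone. Ketalisation (HC(OMe)3, MeOH, pyridinium p-toluenesulfonate) should close 23 to the 2,5-dimethoxy-2,5-dihydrofuran F8. AlMe3 (CH2Cl2, −78 → −20 °C) should ionise the less hindered ketal carbon C13 and methylate it to the 2-methoxy-5,5-dimethyl-2,5-dihydrofuran F9. Mild hydrolysis (pyridinium p-toluenesulfonate, acetone–H2O) then opens the remaining ketal at C10 to 24 with the Z geometry never released.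

**Step 10.** The ylide may act as a base on the α-branched aldehyde. The C3 enolate is β to C1, a carbon leaving group stabilised by three carbonyls, so retro-Michael opening of the six-membered ring is the main risk. The fallback sets out from 18 and returns at 21; it replaces ylide chemistry by a less basic carbonyl addition followed by reductive transposition. Vinylmagnesium bromide (THF, −78 °C) gives the allylic alcohol F5 as both carbinol epimers. Acetylation (Ac2O, pyridine, DMAP) gives F6. Formate reduction of the π-allyl complex (Pd2(dba)3, PBu3, HCO2NH4, zerovalent palladium delivering hydride to the substituted terminus) gives the 3-allyl compound F7. Cross-metathesis with 2-methylbut-2-ene (second-generation Grubbs catalyst) gives 21. This costs one step more than steps 10–12.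

## Further compounds

F1 | step 6 | (2S)-1-bromo-5-methyl-2-(prop-1-en-2-yl)hex-4-ene ((S)-lavandulyl bromide) | CC(C)=CC[C@@H](C(C)=C)CBr
F2 | step 6 | 3-isobutyryl-5-[(2R)-5-methyl-2-(prop-1-en-2-yl)hex-4-en-1-yl]-5-prenylcyclopentane-1,2,4-trione (enol form, both C5 epimers) | CC(C)C(=O)C1=C(O)C(=O)C(CC=C(C)C)(C[C@@H](CC=C(C)C)C(C)=C)C1=O
F3 | step 6 | (1R,3R,5R)-1-isobutyryl-2,2-dimethyl-3,5-diprenylbicyclo[3.2.1]octane-6,7,8-trione | CC(C)=CC[C@@H]1C[C@]2(CC=C(C)C)C(=O)[C@@](C(=O)C(C)C)(C(=O)C2=O)C1(C)C
F4 | step 8 | (1R,3R,5S,6S)-3-(dimethoxymethyl)-6-hydroxy-1-isobutyryl-2,2-dimethyl-6-(5-methylfuran-2-yl)-5-prenylbicyclo[3.2.1]octane-7,8-dione | COC(OC)[C@@H]1C[C@]2(CC=C(C)C)C(=O)[C@@](C(=O)C(C)C)(C(=O)[C@@]2(O)c3ccc(C)o3)C1(C)C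
F5 | step 10 | (1R,3R,5S,6S)-3-(1-hydroxyprop-2-en-1-yl)-1-isobutyryl-2,2-dimethyl-6-(5-methylfuran-2-yl)-5-prenyl-6-(triethylsilyloxy)bicyclo[3.2.1]octane-7,8-dione (both carbinol epimers) | C=CC(O)[C@@H]1C[C@]2(CC=C(C)C)C(=O)[C@@](C(=O)C(C)C)(C(=O)[C@@]2(O[Si](CC)(CC)CC)c3ccc(C)o3)C1(C)C
F6 | step 10 | acetate of F5 (both epimers) | C=CC(OC(C)=O)[C@@H]1C[C@]2(CC=C(C)C)C(=O)[C@@](C(=O)C(C)C)(C(=O)[C@@]2(O[Si](CC)(CC)CC)c3ccc(C)o3)C1(C)C
F7 | step 10 | (1R,3R,5S,6S)-3-allyl-1-isobutyryl-2,2-dimethyl-6-(5-methylfuran-2-yl)-5-prenyl-6-(triethylsilyloxy)bicyclo[3.2.1]octane-7,8-dione | C=CC[C@@H]1C[C@]2(CC=C(C)C)C(=O)[C@@](C(=O)C(C)C)(C(=O)[C@@]2(O[Si](CC)(CC)CC)c3ccc(C)o3)C1(C)C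
F8 | step 14 | bis-ketal of 23: 2,5-dimethoxy-5-methyl-2,5-dihydrofuran-2-yl group on C6, skeleton configuration as in 23, ketal carbons as mixtures | CC(C)=CC[C@@H]1C[C@]2(CC=C(C)C)C(=O)[C@@](C(=O)C(C)C)(C(=O)[C@@]2(O[Si](CC)(CC)CC)C3(OC)C=CC(C)(OC)O3)C1(C)C
F9 | step 14 | methyl lactol ether of 24: 2-methoxy-5,5-dimethyl-2,5-dihydrofuran-2-yl group on C6, skeleton configuration as in 23, ketal carbon as a mixture | CC(C)=CC[C@@H]1C[C@]2(CC=C(C)C)C(=O)[C@@](C(=O)C(C)C)(C(=O)[C@@]2(O[Si](CC)(CC)CC)C3(OC)C=CC(C)(C)O3)C1(C)C
A1 | alternative 1 | methyl 7-(tert-butyldimethylsilyloxy)-3,5-bis(2,2-dimethoxyethyl)-1-isobutyryl-2,2-dimethyl-8-oxobicyclo[3.2.1]octane-6-carboxylate | COC(OC)C[C@@H]1C[C@]2(CC(OC)OC)C(=O)[C@@](C(=O)C(C)C)([C@@H](O[Si](C)(C)C(C)(C)C)[C@H]2C(=O)OC)C1(C)C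
A2 | alternative 2 | 1-isobutyryl-2,2-dimethyl-3,5-diprenyl-6-(triethylsilyloxy)bicyclo[3.2.1]octane-7,8-dione | CC(C)=CC[C@@H]1C[C@]2(CC=C(C)C)C(=O)[C@@](C(=O)C(C)C)(C(=O)[C@H]2O[Si](CC)(CC)CC)C1(C)C
A3 | alternative 3 | cohulupone, 3-isobutyryl-5,5-diprenylcyclopentane-1,2,4-trione (enol form) | CC(C)C(=O)C1=C(O)C(=O)C(CC=C(C)C)(CC=C(C)C)C1=O
A4 | alternative 3 | 1-isobutyryl-2,2-dimethyl-3-(phenylselanyl)-5-prenylbicyclo[3.2.1]octane-6,7,8-trione | c3ccccc3[Se][C@@H]1C[C@]2(CC=C(C)C)C(=O)[C@@](C(=O)C(C)C)(C(=O)C2=O)C1(C)C
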